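**Retrosynthetic overview** (ring atoms O1, C2–C6 as in a pyran-2-one; side chain C1'–C12' counted from the ketone carbon)

1. The C3–C1' bond is cut first: Steglich O-acylation followed by O-to-C acyl shift joins (R)-4-hydroxy-6-methyl-5,6-dihydro-2H-pyran-2-one to a C12 diene diacid whose central carboxyl is held as a tert-butyl ester.
2. The only ring (O1–C2–C3–C4–C5–C6) is opened at O1–C6. C6 is the β-carbon of the C4 ketone and the C2 carboxyl oxygen sits in the same O–C–C–C(=O)–C=C array as in a 2'-hydroxychalcone. The ring and its one stereocentre therefore come from achiral, acyclic (E)-3-oxohex-4-enoic acid by a catalyst-controlled 6-endo-trig oxa-Michael lactonisation.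
3. The diene acid is cut at the C7'–C8' sp2–sp2 bond (Suzuki–Miyaura): an (E)-alkenylboronate from (R)-citronellal (C4' methyl centre) and a (Z)-α-iodoenoate from (S)-2-methylbutan-1-ol (C10' centre).
4. Ring order: the single dihydropyranone ring is formed in step 4, before the fragment union (step 13) and the final ester cleavage (step 14).

Key step: step 4

Assumptions on the chemistry: the sense of induction of the cinchona squaramide in step 4 is taken by analogy with related oxa-Michael cyclisations; the quinidine-derived catalyst is written for the (R)-centre, and its quinine-derived pseudoenantiomer is the equivalent choice if the opposite enone face is delivered. Compound 7 is written as its 4-hydroxy enol tautomer, which equilibrates with the 2,4-dione form.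

**Step 1**
Reactants: 1 tert-butyl acetate; 2 (E)-but-2-enal
Product: 4 tert-butyl (E)-3-hydroxyhex-4-enoate (racemic), via lithium enolate 3 (not isolated)
Conditions: LDA (lithium diisopropylamide), THF, −78 °C; then 2, −78 °C; AcOH quench
Reagents that add atoms: none
Why: Aldol addition of the pre-formed lithium ester enolate to the enal is 1,2-selective at −78 °C; the new carbinol centre forms as a racemate and is erased in step 2.

**Step 2**
Reactants: 4 tert-butyl (E)-3-hydroxyhex-4-enoate
Product: 5 tert-butyl (E)-3-oxohex-4-enoate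
Conditions: Dess–Martin periodinane, CH2Cl2, 0 °C to rt
Reagents that add atoms: none
Why: Dess–Martin oxidation of the secondary allylic alcohol should give the enone β-keto ester under neutral conditions that leave the (E)-alkene and the tert-butyl ester untouched.

**Step 3**
Reactants: 5 tert-butyl (E)-3-oxohex-4-enoate
Product: 6 (E)-3-oxohex-4-enoic acid
Conditions: TFA/CH2Cl2 (1:4), 0 °C; volatiles removed below 10 °C with toluene co-evaporation; crude acid used at once
Reagents that add atoms: none
Why: Acidolysis of the tert-butyl ester (loss of the tert-butyl cation as isobutene) should free the β-keto acid at a temperature at which decarboxylation is slow.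

**Step 4**
Reactants: 6 (E)-3-oxohex-4-enoic acid
Product: 7 (R)-4-hydroxy-6-methyl-5,6-dihydro-2H-pyran-2-one
Conditions: 3-{[3,5-bis(trifluoromethyl)phenyl]amino}-4-{[(9R)-6'-methoxycinchonan-9-yl]amino}cyclobut-3-ene-1,2-dione (squaramide of 9-amino-9-deoxy-epi-quinidine, 10 mol %), toluene (0.02 M), −20 °C
Reagents that add atoms: none
Why: Proposed new method: the quinuclidine nitrogen of the catalyst deprotonates the carboxylic acid of 6 and holds the carboxylate as a chiral ion pair while the squaramide N–H groups bind the C4 ketone oxygen, so that a carboxylate oxygen (O1) adds to the β-carbon C6 of the (E)-crotonyl ketone and the enolate so formed is protonated by the ammonium and tautomerises to the 4-hydroxypyranone; the closest known reaction types are the amine–thiourea and amine–squaramide catalysed intramolecular oxa-Michael additions of phenols and alcohols to enones, among them the chalcone-to-flavanone cyclisation, and a carboxylic acid as the oxygen nucleophile in this array is the new element. The one ring (O1–C2–C3–C4–C5–C6) closes in the 6-endo-trig mode, with the enone carbonyl inside the new ring as in the flavanone case. The single new stereocentre C6 is under catalyst control: the ion-paired carboxylate is delivered to one enantiotopic face of the squaramide-bound enone, taken here as the face that gives (R). The step needs O-attack instead of C-attack, ring closure ahead of decarboxylation and of intermolecular Michael addition, and one enone face; the carboxylate is the only oxygen that can reach C6 through a six-membered transition state, C3 cannot reach C6, low temperature and high dilution should hold back loss of CO2 and oligomerisation, and the defined (E)-geometry presents a single substitution pattern to the catalyst. Enolisation of the product towards C3 takes the C4 ketone out of play and should protect C6 against retro-addition.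

**Step 5**
Reactants: 8 (S)-2-methylbutan-1-ol
Product: 9 (S)-2-methylbutanal
Conditions: TEMPO (cat.), KBr (cat.), NaOCl, NaHCO3 buffer, CH2Cl2/H2O, 0 °C
Reagents that add atoms: none
Why: TEMPO/NaOCl (Anelli-type) oxidation of the primary alcohol stops at the aldehyde, and the cold buffered two-phase medium should keep the α-stereocentre intact.

**Step 6**
Reactants: 9 (S)-2-methylbutanal; 10 tert-butyl (triphenylphosphoranylidene)acetate
Product: 12 tert-butyl (2Z,4S)-2-iodo-4-methylhex-2-enoate, via iodo ylide 11 (not isolated)
Conditions: 10, NIS, CH2Cl2, −20 °C; then 9, −20 °C to rt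
Reagents that add atoms: N-iodosuccinimide, O=C1CCC(=O)N1I
Why: Iodination of the stabilised ylide followed by Wittig olefination should place the alkyl group trans to the ester, i.e. give the (Z)-α-iodoenoate, under neutral conditions that should not epimerise C4; any minor (E)-isomer is to be removed by chromatography.

**Step 7**
Reactants: 13 (R)-citronellal ((R)-3,7-dimethyloct-6-enal)
Product: 14 (R)-4,8-dimethylnon-7-en-1-yne
Conditions: dimethyl (1-diazo-2-oxopropyl)phosphonate, K2CO3, MeOH, 0 °C to rt
Reagents that add atoms: dimethyl (1-diazo-2-oxopropyl)phosphonate, COP(=O)(OC)C(=[N+]=[N-])C(C)=O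
Why: Ohira–Bestmann (Seyferth–Gilbert) homologation converts the aldehyde into the terminal alkyne under mild base, and the methyl stereocentre, β to the carbonyl, is not at risk.

**Step 8**
Reactants: 14 (R)-4,8-dimethylnon-7-en-1-yne
Product: 16 (R)-4-methylhept-6-ynal, via ozonide 15 (not isolated)
Conditions: O3, CH2Cl2, −78 °C, stopped at the first excess of ozone; then PPh3, −78 °C to rt
Reagents that add atoms: ozone, [O-][O+]=O
Why: Ozonolysis (Criegee mechanism) with reductive work-up cleaves the electron-rich trisubstituted alkene much faster than the terminal alkyne, which should be spared when the ozone stream is stopped in time.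

**Step 9**
Reactants: 16 (R)-4-methylhept-6-ynal
Product: 17 methyl (R)-4-methylhept-6-ynoate
Conditions: Oxone (2KHSO5·KHSO4·K2SO4), MeOH, rt
Reagents that add atoms: methanol, CO
Why: Oxidative esterification: the methyl hemiacetal of the aldehyde is oxidised by peroxymonosulfate (Baeyer–Villiger-type hydride shift) to the methyl ester while the alkyne is inert.

**Step 10**
Reactants: 17 methyl (R)-4-methylhept-6-ynoate
Product: 18 methyl (R,E)-4-methyl-7-(4,4,5,5-tetramethyl-1,3,2-dioxaborolan-2-yl)hept-6-enoate
Conditions: pinacolborane, Cp2ZrHCl (5 mol %), Et3N (10 mol %), neat, 50 °C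
Reagents that add atoms: pinacolborane, CC1(C)OBOC1(C)C
Why: Cp2ZrHCl-catalysed hydroboration of the terminal alkyne with pinacolborane is a syn, anti-Markovnikov addition and should give only the (E)-alkenylboronate without reducing the ester.

**Step 11**
Reactants: 12 tert-butyl (2Z,4S)-2-iodo-4-methylhex-2-enoate; 18 methyl (R,E)-4-methyl-7-(4,4,5,5-tetramethyl-1,3,2-dioxaborolan-2-yl)hept-6-enoate
Product: 19 1-tert-butyl 9-methyl (2E,3E,6R)-6-methyl-2-[(S)-2-methylbutylidene]non-3-enedioate
Conditions: Pd(PPh3)4 (5 mol %), K3PO4, THF/H2O, 50 °C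
Reagents that add atoms: none
Why: Suzuki–Miyaura coupling proceeds with retention at both sp2 carbons, so the (E)-alkenyl unit and the (Z)-iodide geometry are carried into the (3E)-alkene and the (2E)-alkylidene of the 2-alkenyl enoate.

**Step 12**
Reactants: 19 1-tert-butyl 9-methyl (2E,3E,6R)-6-methyl-2-[(S)-2-methylbutylidene]non-3-enedioate
Product: 20 (4R,6E,8E,10S)-8-(tert-butoxycarbonyl)-4,10-dimethyldodeca-6,8-dienoic acid
Conditions: LiOH, THF/MeOH/H2O, 0 °C to rt; then 1 M HCl to pH 3
Reagents that add atoms: lithium hydroxide, [Li+].[OH-]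
Why: Saponification distinguishes the unhindered methyl ester from the hindered, conjugated tert-butyl ester.

**Step 13**
Reactants: 20 (4R,6E,8E,10S)-8-(tert-butoxycarbonyl)-4,10-dimethyldodeca-6,8-dienoic acid; 7 (R)-4-hydroxy-6-methyl-5,6-dihydro-2H-pyran-2-one
Product: 22 tert-butyl (2E,3E,6R)-9-[(R)-4-hydroxy-6-methyl-2-oxo-5,6-dihydro-2H-pyran-3-yl]-6-methyl-2-[(S)-2-methylbutylidene]-9-oxonon-3-enoate, via enol ester 21 (not isolated)
Conditions: DCC, DMAP (1.2 equiv), CH2Cl2, 0 °C to rt, then 40 °C
Reagents that add atoms: none
Why: Steglich O-acylation of the 4-hydroxy group followed by DMAP-mediated O-to-C acyl migration (Fries-type rearrangement through the acylpyridinium/enolate ion pair) should put the acyl group on C3, driven by the hydrogen-bonded β-tricarbonyl enol; no stereocentre is touched.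

**Step 14**
Reactants: 22 tert-butyl (2E,3E,6R)-9-[(R)-4-hydroxy-6-methyl-2-oxo-5,6-dihydro-2H-pyran-3-yl]-6-methyl-2-[(S)-2-methylbutylidene]-9-oxonon-3-enoate
Product: 23 (2E,3E,6R)-9-[(R)-4-hydroxy-6-methyl-2-oxo-5,6-dihydro-2H-pyran-3-yl]-6-methyl-2-[(S)-2-methylbutylidene]-9-oxonon-3-enoic acid (target)
Conditions: TFA/CH2Cl2 (1:4), 0 °C to rt
Reagents that add atoms: none
Why: Acidolysis removes the tert-butyl ester as isobutene; the 3-acyl-4-hydroxypyranone, the diene and the three stereocentres should be stable to anhydrous acid at this temperature.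

**Compound list**

1 | tert-butyl acetate | CC(=O)OC(C)(C)C | starting material
2 | (E)-but-2-enal | C/C=C/C=O | starting material
3 | lithium 1-tert-butoxyethen-1-olate (lithium enolate of 1) | [Li+].[O-]C(=C)OC(C)(C)C | intermediate
4 | tert-butyl (E)-3-hydroxyhex-4-enoate (racemic) | C/C=C/C(O)CC(=O)OC(C)(C)C | intermediate
5 | tert-butyl (E)-3-oxohex-4-enoate | C/C=C/C(=O)CC(=O)OC(C)(C)C | intermediate
6 | (E)-3-oxohex-4-enoic acid | C/C=C/C(=O)CC(=O)O | intermediate
7 | (R)-4-hydroxy-6-methyl-5,6-dihydro-2H-pyran-2-one | O=C1C=C(O)C[C@@H](C)O1 | intermediate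
8 | (S)-2-methylbutan-1-ol | CC[C@H](C)CO | starting material
9 | (S)-2-methylbutanal | CC[C@H](C)C=O | intermediate
10 | tert-butyl (triphenylphosphoranylidene)acetate | CC(C)(C)OC(=O)C=P(c1ccccc1)(c1ccccc1)c1ccccc1 | starting material
11 | tert-butyl 2-iodo-2-(triphenylphosphoranylidene)acetate (iodo ylide) | CC(C)(C)OC(=O)C(I)=P(c1ccccc1)(c1ccccc1)c1ccccc1 | intermediate
12 | tert-butyl (2Z,4S)-2-iodo-4-methylhex-2-enoate | CC[C@H](C)/C=C(\I)C(=O)OC(C)(C)C | intermediate
13 | (R)-citronellal, (R)-3,7-dimethyloct-6-enal | O=CC[C@H](C)CCC=C(C)C | starting material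
14 | (R)-4,8-dimethylnon-7-en-1-yne | C#CC[C@H](C)CCC=C(C)C | intermediate
15 | 3,3-dimethyl-5-[(R)-3-methylhex-5-yn-1-yl]-1,2,4-trioxolane (ozonide, epimers at C5) | C#CC[C@H](C)CCC1OOC(C)(C)O1 | intermediate
16 | (R)-4-methylhept-6-ynal | C#CC[C@H](C)CCC=O | intermediate
17 | methyl (R)-4-methylhept-6-ynoate | C#CC[C@H](C)CCC(=O)OC | intermediate
18 | methyl (R,E)-4-methyl-7-(4,4,5,5-tetramethyl-1,3,2-dioxaborolan-2-yl)hept-6-enoate | CC1(C)OB(/C=C/C[C@H](C)CCC(=O)OC)OC1(C)C | intermediate
19 | 1-tert-butyl 9-methyl (2E,3E,6R)-6-methyl-2-[(S)-2-methylbutylidene]non-3-enedioate | CC[C@H](C)/C=C(\C=C\C[C@H](C)CCC(=O)OC)C(=O)OC(C)(C)C | intermediate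
20 | (4R,6E,8E,10S)-8-(tert-butoxycarbonyl)-4,10-dimethyldodeca-6,8-dienoic acid | CC[C@H](C)/C=C(\C=C\C[C@H](C)CCC(=O)O)C(=O)OC(C)(C)C | intermediate
21 | (R)-2-methyl-6-oxo-3,6-dihydro-2H-pyran-4-yl (4R,6E,8E,10S)-8-(tert-butoxycarbonyl)-4,10-dimethyldodeca-6,8-dienoate (enol ester) | CC[C@H](C)/C=C(\C=C\C[C@H](C)CCC(=O)OC1=CC(=O)O[C@H](C)C1)C(=O)OC(C)(C)C | intermediate
22 | tert-butyl (2E,3E,6R)-9-[(R)-4-hydroxy-6-methyl-2-oxo-5,6-dihydro-2H-pyran-3-yl]-6-methyl-2-[(S)-2-methylbutylidene]-9-oxonon-3-enoate | CC[C@H](C)/C=C(\C=C\C[C@H](C)CCC(=O)C1=C(O)C[C@@H](C)OC1=O)C(=O)OC(C)(C)C | intermediate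
23 | (2E,3E,6R)-9-[(R)-4-hydroxy-6-methyl-2-oxo-5,6-dihydro-2H-pyran-3-yl]-6-methyl-2-[(S)-2-methylbutylidene]-9-oxonon-3-enoic acid | CC[C@H](C)/C=C(\C=C\C[C@H](C)CCC(=O)C1=C(O)C[C@@H](C)OC1=O)C(=O)O | target

**Step count and risks**

Total step count: 14. Longest linear sequence: 8 steps (steps 7 to 14, from (R)-citronellal).

Steps most likely to fail:

1. Step 4 (proposed new method). The catalyst may discriminate poorly between the two enone faces. The β-keto acid may lose CO2 before it cyclises. Acid-promoted or uncatalysed background closure would give racemic material, and intermolecular Michael addition would give oligomers. The fallback sets out from 1 and comes back at 7. The lithium enolate 3 (made from 1 with excess LDA in THF at −78 °C) is acylated by commercial methyl (R)-3-hydroxybutanoate in a crossed Claisen condensation to give tert-butyl (R)-5-hydroxy-3-oxohexanoate F1. F1 is then lactonised with TFA in CH2Cl2 to 7. In this fallback the C6 configuration comes from the chiral pool and the ring closes at the acyl carbon instead.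

2. Step 13. The sequence may stall at the enol ester 21. The activated acid may be diverted to an N-acylurea. Base-induced β-elimination could open the lactone and erode C6. The fallback sets out from 20 and comes back at 22. Acid 20 is condensed with Meldrum's acid (DCC, DMAP, CH2Cl2) to the acyl Meldrum's acid tert-butyl (2E,3E,6R)-9-(2,2-dimethyl-4,6-dioxo-1,3-dioxan-5-ylidene)-9-hydroxy-6-methyl-2-[(S)-2-methylbutylidene]non-3-enoate F2. Heating F2 with methyl (R)-3-hydroxybutanoate in toluene at 80 °C should trap the acylketene as the β-keto ester 1-tert-butyl 11-[(R)-4-methoxy-4-oxobutan-2-yl] (2E,3E,6R)-6-methyl-2-[(S)-2-methylbutylidene]-9-oxoundec-3-enedioate F3. A Lacey–Dieckmann cyclisation of F3 (KOtBu, THF/tBuOH, 0 °C) then closes the 3-acylpyranone and gives 22 without use of 7.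

3. Step 6. Z/E control may be poor, the deactivated iodo ylide may react slowly with the α-branched aldehyde, and the α-stereocentre may epimerise during a long reaction. The fallback sets out from 9 and comes back at 19. tert-Butyl 2,2,2-tribromoacetate F4 is made from tribromoacetic acid and tert-butyl 2,2,2-trichloroacetimidate. Olefination of 9 with F4 mediated by CrCl2 in THF at rt, a reaction type known for high (Z)-selectivity with α-haloacrylates, should give tert-butyl (2Z,4S)-2-bromo-4-methylhex-2-enoate F5. F5 takes the place of 12 in the Suzuki–Miyaura coupling of step 11 and gives 19.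

**Further compounds**

F1 | step 4 | tert-butyl (R)-5-hydroxy-3-oxohexanoate | C[C@@H](O)CC(=O)CC(=O)OC(C)(C)C
F2 | step 13 | tert-butyl (2E,3E,6R)-9-(2,2-dimethyl-4,6-dioxo-1,3-dioxan-5-ylidene)-9-hydroxy-6-methyl-2-[(S)-2-methylbutylidene]non-3-enoate | CC[C@H](C)/C=C(\C=C\C[C@H](C)CCC(O)=C1C(=O)OC(C)(C)OC1=O)C(=O)OC(C)(C)C
F3 | step 13 | 1-tert-butyl 11-[(R)-4-methoxy-4-oxobutan-2-yl] (2E,3E,6R)-6-methyl-2-[(S)-2-methylbutylidene]-9-oxoundec-3-enedioate | CC[C@H](C)/C=C(\C=C\C[C@H](C)CCC(=O)CC(=O)O[C@H](C)CC(=O)OC)C(=O)OC(C)(C)C
F4 | step 6 | tert-butyl 2,2,2-tribromoacetate | CC(C)(C)OC(=O)C(Br)(Br)Br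
F5 | step 6 | tert-butyl (2Z,4S)-2-bromo-4-methylhex-2-enoate | CC[C@H](C)/C=C(\Br)C(=O)OC(C)(C)C
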